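**Strategy.** The cyclohexanone (C1 carbonyl, C2 CHMe, C3 quaternary, C4 CHMe, C5, C6) hides an arene: C3–C6 plus the CH2 (C7) and carbinol carbon (C8) on C3 are the ring of 2-methoxy-3,4-dimethylphenol, its oxygen becoming the C8 oxygen. Oxidative dearomatization to a masked o-benzoquinone and a Diels–Alder reaction with a chiral (Z)-propenyl ether (C1, C2, C2-methyl) build the cyclohexanone ring across the former para carbons C3 and C6, forming C1–C6 and C2–C3 and setting C2 and C3 in one operation. The precursor is the flat dienone plus the enol ether; demethoxylation, hydrogenation (C4) and retro-Claisen cleavage of C6–C8 then release the side arm.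

Key step: step 4

Assumption: compounds 1, 2, 5, 18 and 20 are taken as commercial; atom labels C1–C8 are those defined above; the target is treated as the open δ-hydroxy ketone (any hemiketal tautomer equilibrates with it).

**Step 1**
Reactants: 1 (R)-1-(2,4,6-triisopropylphenyl)ethanol; 2 allyl bromide
Product: 3 allyl (R)-1-(2,4,6-triisopropylphenyl)ethyl ether
Conditions: NaH, THF/DMF, 0 °C → rt
Reagents that add atoms: none
Why: Williamson ether synthesis, in which the sodium alkoxide of 1 should displace bromide from the primary allylic carbon (SN2) without touching the benzylic stereocenter.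

**Step 2**
Reactants: 3 allyl (R)-1-(2,4,6-triisopropylphenyl)ethyl ether
Product: 4 (Z)-prop-1-enyl (R)-1-(2,4,6-triisopropylphenyl)ethyl ether
Conditions: KOtBu (0.3 equiv), DMSO, 60 °C
Reagents that add atoms: none
Why: Base-mediated allyl-to-propenyl ether isomerization, in which the oxygen-chelated cis-allyl anion is protonated at the terminal carbon and should give the (Z)-enol ether selectively, the benzylic stereocenter being unaffected.

**Step 3**
Reactants: 5 2,3-dimethylanisole
Product: 8 2-methoxy-3,4-dimethylphenol, via aryllithium 6 (not isolated), via arylboronate 7 (not isolated)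
Conditions: s-BuLi, TMEDA, THF, −78 → −20 °C; B(OMe)3, −78 °C → rt; H2O2, aq NaOH, 0 °C
Reagents that add atoms: hydrogen peroxide, OO
Why: Directed ortho-metalation, borylation and boronate oxidation, in which the methoxy group should direct lithiation to its only free ortho position (it is a poor director of lateral metalation) and peroxide-induced aryl migration from boron to oxygen installs the hydroxyl there.

**Step 4**
Reactants: 8 2-methoxy-3,4-dimethylphenol; 4 (Z)-prop-1-enyl (R)-1-(2,4,6-triisopropylphenyl)ethyl ether
Product: 10 (1R,4R,7R,8R)-3,3-dimethoxy-4,5,8-trimethyl-7-[(1R)-1-(2,4,6-triisopropylphenyl)ethoxy]bicyclo[2.2.2]oct-5-en-2-one (7-alkoxy and 8-methyl both endo), via masked o-benzoquinone 9 (not isolated)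
Conditions: PhI(OAc)2, MeOH, 0 °C; evaporate; 4 (2 equiv), toluene, 80 °C
Reagents that add atoms: methanol, CO
Why: PhI(OAc)2 oxidises phenol 8 to a phenoxenium ion that methanol captures at the methoxy-bearing carbon, so the arene is dearomatized to the linearly conjugated 2,4-dienone 9, which adds enol ether 4 in an inverse-electron-demand Diels–Alder reaction. The closest known reaction type is the Diels–Alder reaction of masked o-benzoquinones with enol ethers such as benzyl vinyl ether or 2,3-dihydrofuran, which is ortho- and endo-selective. The new six-membered ring C1–C2–C3–C4–C5–C6 closes by a concerted, asynchronous suprafacial [4π+2π] cycloaddition across the former para carbons C3 and C6 of the arene (C2–C3 leading, C1–C6 following), leaving C7(OMe)2–C8(=O) as the third bridge of a bicyclo[2.2.2]octenone. C2 and the quaternary C3 are set relative to each other by the Z geometry of 4 and the endo orientation of its alkoxy group, which place the C2 methyl and the C1 oxygen syn to the new C4=C5 bridge and hence the C2 methyl cis to the C3 methyl in the later cyclohexanone; C1 and C6 follow from suprafacial addition and are erased later. The absolute sense is set by the (R)-auxiliary: in the s-trans enol ether conformer with the carbinol C–H in the alkene plane the triisopropylphenyl group covers one π face, so the dienone should add to the other, and because the auxiliary is chiral any minor facial isomer is a separable diastereomer. The step needs regioselectivity, secured by the match of the nucleophilic C2 of 4 with the electrophilic δ-carbon C3 of the dienone (alkoxy carbon C1 to the α-carbon C6), and chemoselectivity over dienone dimerization, secured by the two methyl groups on the C3=C4 bond that make it a poor dienophile.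

**Step 5**
Reactants: 10 the Diels–Alder adduct
Product: 11 (1R,4R,7R,8R)-4,5,8-trimethyl-7-[(1R)-1-(2,4,6-triisopropylphenyl)ethoxy]bicyclo[2.2.2]oct-5-en-2-one
Conditions: SmI2 (5 equiv), THF/MeOH, 0 °C; aq work-up
Reagents that add atoms: none
Why: Reductive cleavage of an α-alkoxy ketone by SmI2, in which the ketyl expels the α-methoxide and the samarium enolate is protonated, twice in succession, so that C7 should become CH2 while the β-alkoxy group, the alkene and all stereocenters stay untouched.

**Step 6**
Reactants: 11 the demethoxylated bicyclooctenone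
Product: 12 (1R,4S,5R,6R,8R)-4,5,8-trimethyl-6-[(1R)-1-(2,4,6-triisopropylphenyl)ethoxy]bicyclo[2.2.2]octan-2-one
Conditions: H2 (4 atm), Pd/C, EtOAc, rt
Reagents that add atoms: none
Why: Heterogeneous catalytic hydrogenation, in which the endo C2 methyl and the endo alkoxy group screen the face of C4=C5 that is syn to the C1–C2 bridge, so hydrogen should be delivered syn from the face toward the C7–C8 bridge, turning the C4 methyl toward the C1–C2 bridge, i.e. cis to the C3 methyl in the later cyclohexanone.

**Step 7**
Reactants: 12 the saturated ether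
Product: 13 (1R,4S,5R,6R,8R)-6-hydroxy-4,5,8-trimethylbicyclo[2.2.2]octan-2-one
Conditions: CF3CO2H, CH2Cl2, 0 °C
Reagents that add atoms: none
Why: Acidolysis of a hindered secondary benzylic ether (SN1/E1), in which the benzylic carbon ionizes and loses a proton to the styrene, so the C1 hydroxyl is released with retention because the C1–O bond is not broken, and the bridgehead C6 blocks β-elimination.

**Step 8**
Reactants: 13 the hydroxy ketone
Product: 14 (1S,3R,4S,8R)-3,4,8-trimethylbicyclo[2.2.2]octane-2,6-dione
Conditions: triacetoxyperiodinane (DMP), CH2Cl2, 0 °C → rt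
Reagents that add atoms: none
Why: Periodinane oxidation of the secondary alcohol (ligand exchange, then α-hydrogen abstraction) should give the 1,3-diketone under neutral conditions that avoid retro-aldol cleavage of 13.

**Step 9**
Reactants: 14 the bicyclic 1,3-diketone
Product: 15 methyl 2-[(1S,2R,6R)-1,2,6-trimethyl-3-oxocyclohexyl]acetate
Conditions: K2CO3 (0.2 equiv), MeOH, 0 °C
Reagents that add atoms: methanol, CO
Why: Retro-Claisen fragmentation, in which the bridgehead C6–H between the carbonyls cannot be enolized, so methoxide should add to the less hindered C8 carbonyl (CH2-flanked, whereas C1 is flanked by the methyl-bearing C2) and expel the C1 enolate with relief of bicyclic strain; C2 keeps its configuration under these mild conditions and is expected to be the equatorial, thermodynamically preferred epimer in any case.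

**Step 10**
Reactants: 15 the keto ester
Product: 16 2-[(1S,2R,6R)-3-hydroxy-1,2,6-trimethylcyclohexyl]ethan-1-ol (mixture of epimers at the ring carbinol)
Conditions: LiAlH4, THF, 0 °C; aq work-up
Reagents that add atoms: none
Why: Hydride reduction of ester and ketone to the diol, the new ring carbinol center being formed without control, which is irrelevant because it is reoxidized.

**Step 11**
Reactants: 16 the diol
Product: 17 2-[(1S,2R,6R)-1,2,6-trimethyl-3-oxocyclohexyl]acetaldehyde
Conditions: (COCl)2, DMSO, CH2Cl2, −78 °C; Et3N, −78 → 0 °C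
Reagents that add atoms: none
Why: Swern oxidation, in which both hydroxyls are converted into alkoxysulfonium ions before base is added, so both should be oxidized at once without lactol or lactone formation from the 1,5-related hydroxy aldehyde, and the low temperature protects the α-stereocenter C2.

**Step 12**
Reactants: 18 orcinol (5-methylbenzene-1,3-diol)
Product: 19 1,3-bis(methoxymethoxy)-5-methylbenzene
Conditions: NaH, MOMCl, DMF, 0 °C → rt
Reagents that add atoms: chloromethyl methyl ether, COCCl
Why: Williamson-type O-alkylation of both phenoxides by the chloromethyl ether should give the bis-acetal, which also serves as the ortho-directing group for the next step.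

**Step 13**
Reactants: 19 1,3-bis(methoxymethoxy)-5-methylbenzene; 20 1-bromobut-2-yne
Product: 22 2-(but-2-yn-1-yl)-1,3-bis(methoxymethoxy)-5-methylbenzene, via aryllithium 21 (not isolated)
Conditions: n-BuLi, THF, 0 °C; 20, −78 °C → rt
Reagents that add atoms: none
Why: Directed ortho-metalation at the position flanked by both acetal oxygens, then SN2 alkylation of the aryllithium by the primary propargylic bromide in the absence of copper, which should avoid allene formation.

**Step 14**
Reactants: 22 the butynyl arene
Product: 23 2-(but-2-yn-1-yl)-4-chloro-1,3-bis(methoxymethoxy)-5-methylbenzene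
Conditions: NCS (1.0 equiv), DMF, rt
Reagents that add atoms: N-chlorosuccinimide, ClN1C(=O)CCC1=O
Why: Electrophilic aromatic chlorination should occur at one of the two equivalent free positions, each ortho and para to an acetal oxygen, while the alkyne is inert to the reagent.

**Step 15**
Reactants: 23 the chloro aryl alkyne; 17 the keto aldehyde
Product: 26 (2R,3S,4R)-3-[(2S,3E)-5-[3-chloro-2,6-bis(methoxymethoxy)-4-methylphenyl]-2-hydroxy-3-methylpent-3-en-1-yl]-2,3,4-trimethylcyclohexan-1-one, via alkenylzirconocene 24 (not isolated), via alkenylzinc 25 (not isolated)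
Conditions: Cp2Zr(H)Cl (slight excess), CH2Cl2, rt; Me2Zn, toluene, −65 °C; (+)-MIB [(2R)-3-exo-morpholinoisoborneol, 10 mol%], then 17, −30 °C
Reagents that add atoms: none
Why: Syn hydrozirconation should place zirconium on the methyl-bearing alkyne carbon (the less hindered one after equilibration) and so fix the E geometry, zirconium-to-zinc transmetalation gives an alkenylzinc that adds to the aldehyde but not the ketone, and the zinc aminoalkoxide of (+)-MIB should direct the alkenyl group to the Re face to set the (S)-carbinol C8 under catalyst control.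

**Step 16**
Reactants: 26 the bis(methoxymethyl) ether
Product: 27 (2R,3S,4R)-3-[(2S,3E)-5-(3-chloro-2,6-dihydroxy-4-methylphenyl)-2-hydroxy-3-methylpent-3-en-1-yl]-2,3,4-trimethylcyclohexan-1-one
Conditions: NaHSO4·SiO2, CH2Cl2, rt
Reagents that add atoms: none
Why: Acid-catalysed hydrolysis of the phenolic methoxymethyl acetals on a solid acid should be mild enough to leave the allylic alcohol, the ketone and the stereocenters alone.

**Step 17**
Reactants: 27 the resorcinol
Product: 28 2-chloro-5-hydroxy-6-[(2E,4S)-4-hydroxy-3-methyl-5-[(1S,2R,6R)-1,2,6-trimethyl-3-oxocyclohexyl]pent-2-en-1-yl]-3-methylcyclohexa-2,5-diene-1,4-dione (target)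
Conditions: ON(SO3K)2 (2.5 equiv), KH2PO4 buffer, acetone/H2O, 0 °C → rt
Reagents that add atoms: potassium nitrosodisulfonate, [K+].[K+].[O]N(S(=O)(=O)[O-])S(=O)(=O)[O-]
Why: Teuber oxidation, in which the nitroxyl radical forms the phenoxyl radical and a second equivalent couples at the only unsubstituted ring carbon (para to one hydroxyl), so the p-quinone should form with the other hydroxyl kept as the hydroxyquinone and no stereocenter affected.

**Compound list**

1 | (R)-1-(2,4,6-triisopropylphenyl)ethanol | C[C@@H](O)c1c(C(C)C)cc(C(C)C)cc1C(C)C | starting material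
2 | allyl bromide | C=CCBr | starting material
3 | allyl (R)-1-(2,4,6-triisopropylphenyl)ethyl ether | C=CCO[C@H](C)c1c(C(C)C)cc(C(C)C)cc1C(C)C | intermediate
4 | (Z)-prop-1-enyl (R)-1-(2,4,6-triisopropylphenyl)ethyl ether | C/C=C\O[C@H](C)c1c(C(C)C)cc(C(C)C)cc1C(C)C | intermediate
5 | 2,3-dimethylanisole | COc1cccc(C)c1C | starting material
6 | (2-methoxy-3,4-dimethylphenyl)lithium | COc1c([Li])ccc(C)c1C | intermediate
7 | dimethyl (2-methoxy-3,4-dimethylphenyl)boronate | COB(OC)c1ccc(C)c(C)c1OC | intermediate
8 | 2-methoxy-3,4-dimethylphenol | COc1c(O)ccc(C)c1C | intermediate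
9 | 6,6-dimethoxy-4,5-dimethylcyclohexa-2,4-dien-1-one | COC1(OC)C(=O)C=CC(C)=C1C | intermediate
10 | (1R,4R,7R,8R)-3,3-dimethoxy-4,5,8-trimethyl-7-[(1R)-1-(2,4,6-triisopropylphenyl)ethoxy]bicyclo[2.2.2]oct-5-en-2-one | O=C1C(OC)(OC)[C@@]2(C)C(C)=C[C@@H]1[C@H](O[C@H](C)c3c(C(C)C)cc(C(C)C)cc3C(C)C)[C@@H]2C | intermediate
11 | (1R,4R,7R,8R)-4,5,8-trimethyl-7-[(1R)-1-(2,4,6-triisopropylphenyl)ethoxy]bicyclo[2.2.2]oct-5-en-2-one | O=C1C[C@@]2(C)C(C)=C[C@@H]1[C@H](O[C@H](C)c3c(C(C)C)cc(C(C)C)cc3C(C)C)[C@@H]2C | intermediate
12 | (1R,4S,5R,6R,8R)-4,5,8-trimethyl-6-[(1R)-1-(2,4,6-triisopropylphenyl)ethoxy]bicyclo[2.2.2]octan-2-one | O=C1C[C@@]2(C)[C@H](C)C[C@@H]1[C@H](O[C@H](C)c3c(C(C)C)cc(C(C)C)cc3C(C)C)[C@@H]2C | intermediate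
13 | (1R,4S,5R,6R,8R)-6-hydroxy-4,5,8-trimethylbicyclo[2.2.2]octan-2-one | O=C1C[C@@]2(C)[C@H](C)C[C@@H]1[C@H](O)[C@@H]2C | intermediate
14 | (1S,3R,4S,8R)-3,4,8-trimethylbicyclo[2.2.2]octane-2,6-dione | O=C1C[C@@]2(C)[C@H](C)C[C@@H]1C(=O)[C@@H]2C | intermediate
15 | methyl 2-[(1S,2R,6R)-1,2,6-trimethyl-3-oxocyclohexyl]acetate | COC(=O)C[C@@]1(C)[C@H](C)CCC(=O)[C@@H]1C | intermediate
16 | 2-[(1S,2R,6R)-3-hydroxy-1,2,6-trimethylcyclohexyl]ethan-1-ol (epimers at the ring carbinol) | OCC[C@@]1(C)[C@H](C)CCC(O)[C@@H]1C | intermediate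
17 | 2-[(1S,2R,6R)-1,2,6-trimethyl-3-oxocyclohexyl]acetaldehyde | O=CC[C@@]1(C)[C@H](C)CCC(=O)[C@@H]1C | intermediate
18 | orcinol (5-methylbenzene-1,3-diol) | Cc1cc(O)cc(O)c1 | starting material
19 | 1,3-bis(methoxymethoxy)-5-methylbenzene | COCOc1cc(C)cc(OCOC)c1 | intermediate
20 | 1-bromobut-2-yne | CC#CCBr | starting material
21 | [2,6-bis(methoxymethoxy)-4-methylphenyl]lithium | COCOc1cc(C)cc(OCOC)c1[Li] | intermediate
22 | 2-(but-2-yn-1-yl)-1,3-bis(methoxymethoxy)-5-methylbenzene | COCOc1cc(C)cc(OCOC)c1CC#CC | intermediate
23 | 2-(but-2-yn-1-yl)-4-chloro-1,3-bis(methoxymethoxy)-5-methylbenzene | COCOc1cc(C)c(Cl)c(OCOC)c1CC#CC | intermediate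
24 | chloro[(E)-4-aryl-but-2-en-2-yl]zirconocene (aryl = 3-chloro-2,6-bis(methoxymethoxy)-4-methylphenyl) | COCOc1cc(C)c(Cl)c(OCOC)c1C/C=C(\C)[Zr](Cl)(C2C=CC=C2)C2C=CC=C2 | intermediate
25 | [(E)-4-aryl-but-2-en-2-yl](methyl)zinc (same aryl) | COCOc1cc(C)c(Cl)c(OCOC)c1C/C=C(\C)[Zn]C | intermediate
26 | (2R,3S,4R)-3-[(2S,3E)-5-[3-chloro-2,6-bis(methoxymethoxy)-4-methylphenyl]-2-hydroxy-3-methylpent-3-en-1-yl]-2,3,4-trimethylcyclohexan-1-one | COCOc1cc(C)c(Cl)c(OCOC)c1C/C=C(\C)[C@@H](O)C[C@@]2(C)[C@H](C)CCC(=O)[C@@H]2C | intermediate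
27 | (2R,3S,4R)-3-[(2S,3E)-5-(3-chloro-2,6-dihydroxy-4-methylphenyl)-2-hydroxy-3-methylpent-3-en-1-yl]-2,3,4-trimethylcyclohexan-1-one | Oc1cc(C)c(Cl)c(O)c1C/C=C(\C)[C@@H](O)C[C@@]2(C)[C@H](C)CCC(=O)[C@@H]2C | intermediate
28 | 2-chloro-5-hydroxy-6-[(2E,4S)-4-hydroxy-3-methyl-5-[(1S,2R,6R)-1,2,6-trimethyl-3-oxocyclohexyl]pent-2-en-1-yl]-3-methylcyclohexa-2,5-diene-1,4-dione | CC1=C(Cl)C(=O)C(C/C=C(\C)[C@@H](O)C[C@@]2(C)[C@H](C)CCC(=O)[C@@H]2C)=C(O)C1=O | target

**Step count and risks**

Total step count: 17. Longest linear sequence: 13 steps (steps 1, 2, 4–11 and 15–17, from 1).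

Steps most likely to fail:

Step 4. The hindered cis-enol ether may add too slowly to the dienone, so that dienone dimerization and loss of the auxiliary-bearing enol ether compete, and π-facial control by the auxiliary may be incomplete. The fallback sets out from 8. Compound 8 is oxidized as in step 4 and the dienone is heated with a large excess of cheap benzyl (Z)-prop-1-enyl ether F1 (from allyl benzyl ether, KOtBu, DMSO), which should give the racemic adduct F2. SmI2 as in step 5 gives the racemic demethoxylated enone F3. Hydrogen over Pd(OH)2/C saturates the alkene from the same face and cleaves the benzyl ether in one operation to the racemic hydroxy ketone F4. Lipase-catalysed kinetic resolution (vinyl acetate, t-BuOMe; Burkholderia cepacia lipase as first candidate, the enzyme being chosen so that the unwanted enantiomer is acetylated to acetate F5) leaves 13, where the route is rejoined.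

Step 6. Hydrogen uptake may stall or the double bond may migrate, because the C4 methyl is forced against the endo C2 methyl as the bicyclic product forms. The fallback sets out from 11. The auxiliary is removed with CF3CO2H to give hydroxy enone F6, periodinane oxidation gives ene-dione F7, and K2CO3/MeOH opens it to cyclohexenyl keto ester F8 (kinetic α-protonation of the dienolate should keep the alkene out of conjugation). Radical hydrogen-atom-transfer hydrogenation of the trisubstituted alkene (Mn(dpm)3, PhSiH3, t-BuOOH, i-PrOH) should then favour the thermodynamically preferred product with the C4 methyl equatorial and cis to the C3 methyl, giving 15, where the route is rejoined.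

Step 15. Regio-leakage in the hydrozirconation and background addition promoted by the zirconocene by-product may erode control at the carbinol carbon. The fallback sets out from 23 and 17. The alkenylzirconocene from 23 is iodinated (I2) to vinyl iodide F9, which is coupled with 17 in a Nozaki–Hiyama–Kishi reaction (CrCl2, NiCl2 cat., DMF; aldehyde-selective). This should give 26 together with its carbinol epimer F10. After separation, F10 is inverted by a Mitsunobu reaction (4-nitrobenzoic acid, PPh3, DIAD) to 4-nitrobenzoate F11, and methanolysis (K2CO3, MeOH) returns 26.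

**Further compounds**

F1 | step 4 | benzyl (Z)-prop-1-enyl ether | C/C=C\OCc1ccccc1
F2 | step 4 | racemic (1R*,4R*,7R*,8R*)-7-(benzyloxy)-3,3-dimethoxy-4,5,8-trimethylbicyclo[2.2.2]oct-5-en-2-one (one enantiomer drawn) | O=C1C(OC)(OC)[C@@]2(C)C(C)=C[C@@H]1[C@H](OCc3ccccc3)[C@@H]2C
F3 | step 4 | racemic (1R*,4R*,7R*,8R*)-7-(benzyloxy)-4,5,8-trimethylbicyclo[2.2.2]oct-5-en-2-one (one enantiomer drawn) | O=C1C[C@@]2(C)C(C)=C[C@@H]1[C@H](OCc3ccccc3)[C@@H]2C
F4 | step 4 | racemic 6-hydroxy-4,5,8-trimethylbicyclo[2.2.2]octan-2-one (racemate of 13; one enantiomer drawn) | O=C1C[C@@]2(C)[C@H](C)C[C@@H]1[C@H](O)[C@@H]2C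
F5 | step 4 | O-acetyl derivative of the enantiomer of 13 | O=C1C[C@]2(C)[C@@H](C)C[C@H]1[C@@H](OC(C)=O)[C@H]2C
F6 | step 6 | (1R,4R,7R,8R)-7-hydroxy-4,5,8-trimethylbicyclo[2.2.2]oct-5-en-2-one | O=C1C[C@@]2(C)C(C)=C[C@@H]1[C@H](O)[C@@H]2C
F7 | step 6 | (1S,3R,4R)-3,4,8-trimethylbicyclo[2.2.2]oct-7-ene-2,6-dione | O=C1C[C@@]2(C)C(C)=C[C@@H]1C(=O)[C@@H]2C
F8 | step 6 | methyl 2-[(1R,6R)-1,2,6-trimethyl-5-oxocyclohex-2-en-1-yl]acetate | COC(=O)C[C@@]1(C)C(C)=CCC(=O)[C@@H]1C
F9 | step 15 | 4-chloro-2-[(2E)-3-iodobut-2-en-1-yl]-1,3-bis(methoxymethoxy)-5-methylbenzene | COCOc1cc(C)c(Cl)c(OCOC)c1C/C=C(\C)I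
F10 | step 15 | (2R,3S,4R)-3-[(2R,3E)-5-[3-chloro-2,6-bis(methoxymethoxy)-4-methylphenyl]-2-hydroxy-3-methylpent-3-en-1-yl]-2,3,4-trimethylcyclohexan-1-one (carbinol epimer of 26) | COCOc1cc(C)c(Cl)c(OCOC)c1C/C=C(\C)[C@H](O)C[C@@]2(C)[C@H](C)CCC(=O)[C@@H]2C
F11 | step 15 | 4-nitrobenzoate of 26 (ester at the (S)-carbinol) | COCOc1cc(C)c(Cl)c(OCOC)c1C/C=C(\C)[C@@H](OC(=O)c3ccc(cc3)[N+](=O)[O-])C[C@@]2(C)[C@H](C)CCC(=O)[C@@H]2C
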